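## Retrosynthetic overview

- Ring numbering of the target quinone: C1 = carbonyl carbon between C2 (OMe) and C6 (nonadecyl), C3 = CH, C4 = second carbonyl, C5 = CH. The ring bond C2–C3 is disconnected, which leads back to an open-chain (Z)-ene-dione, used as its bis(silyl enol ether).
- Enabling feature: C1 and C4 are 1,4-related carbonyl carbons, so C2 and C3 are the two alpha (donor) carbons of a 1,4-dicarbonyl unit. Their union is a coupling of like polarity, achieved by anodic oxidation; the ring's C5=C6 double bond, kept Z in the precursor, holds them together, and the resulting hydroquinone is oxidized on to the quinone in the same electrolysis.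
- The (Z)-ene-dione comes from oxidative opening of a temporary furan ring: furan C2 and C5 become the carbonyls C1 and C4, and furan C3=C4 becomes C6=C5.
- The 2,3,5-trisubstituted furan is built from 3-bromofuran by C2 methoxymethylation, C3 Kumada coupling with the chain of 1-bromononadecane, and C5 methylation.
- Ring order: the furan ring is bought and opened in step 4; the only ring of the target, the quinone ring, is closed last.

Key step: step 6

Remark: the enol ether at the CH(OMe) terminus of the step 5 product is drawn Z, as expected for soft enolization of an alpha-alkoxy ketone; this geometry has no bearing on the outcome, because that carbon becomes sp2 in the target.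

## Route

Step 1
Reactants: 1 3-bromofuran
Product: 3 3-bromo-2-(methoxymethyl)furan, via (3-bromofuran-2-yl)lithium 2 (not isolated)
Conditions: LiN(i-Pr)2 (LDA), THF, −78 °C; then MOMCl, −78 → 0 °C
Reagents that add atoms: chloromethyl methyl ether (MOMCl), COCCl
Why: Directed lithiation with an amide base removes the C2 proton, which is flanked by the ring oxygen and the bromine, without halogen–metal exchange, and the 2-furyllithium is alkylated by the highly reactive alpha-chloro ether.

Step 2
Reactants: 3 3-bromo-2-(methoxymethyl)furan; 4 1-bromononadecane
Product: 6 2-(methoxymethyl)-3-nonadecylfuran, via nonadecylmagnesium bromide 5 (not isolated)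
Conditions: 4, Mg, THF, 50 °C; then 3, NiCl2(dppp) (3 mol %), THF, 0 °C → reflux
Reagents that add atoms: none
Why: Kumada–Tamao–Corriu coupling, in which the C3–Br bond adds oxidatively to zerovalent nickel, the primary alkyl Grignard reagent transmetallates and reductive elimination follows, with the chelating dppp ligand suppressing beta-hydride elimination and the furfuryl methyl ether inert to both partners.

Step 3
Reactants: 6 2-(methoxymethyl)-3-nonadecylfuran
Product: 8 2-(methoxymethyl)-5-methyl-3-nonadecylfuran, via [5-(methoxymethyl)-4-nonadecylfuran-2-yl]lithium 7 (not isolated)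
Conditions: n-BuLi, THF, −20 → 0 °C; then MeI, 0 °C → rt
Reagents that add atoms: iodomethane, CI
Why: With C2 and C3 substituted, C5 is the only alpha position left, so ring alpha-lithiation of the furan occurs there (faster than deprotonation of the CH2OMe group at low temperature) and the furyllithium is methylated by MeI.

Step 4
Reactants: 8 2-(methoxymethyl)-5-methyl-3-nonadecylfuran
Product: 9 (3Z)-1-methoxy-3-nonadecylhex-3-ene-2,5-dione
Conditions: mCPBA (1.05 equiv), NaHCO3, CH2Cl2, 0 °C
Reagents that add atoms: 3-chloroperoxybenzoic acid (mCPBA), O=C(OO)c1cccc(Cl)c1
Why: Oxidative ring opening of a 2,5-dialkylfuran, in which epoxidation of the electron-rich ring and opening of the epoxide give the ene-dione with the cis (Z) geometry imposed by the former ring, while the bicarbonate buffer and low temperature should prevent acid-induced Z-to-E isomerization.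

Step 5
Reactants: 9 (3Z)-1-methoxy-3-nonadecylhex-3-ene-2,5-dione
Product: 10 (1Z,3Z)-2,5-bis(tert-butyldimethylsilyloxy)-1-methoxy-3-nonadecylhexa-1,3,5-triene
Conditions: TBSOTf (2.5 equiv), Et3N (4 equiv), CH2Cl2, −78 → 0 °C; pentane/cold aq. NaHCO3 work-up, used crude
Reagents that add atoms: tert-butyldimethylsilyl trifluoromethanesulfonate (TBSOTf), CC(C)(C)[Si](C)(C)OS(=O)(=O)C(F)(F)F
Why: Soft enolization (silyl triflate/amine) of both ketones, each of which has only one enolizable alpha position (CH3 and CH2OMe, the other side of each carbonyl being vinylic), should give a single bis(silyl enol ether) with the Z enol ether geometry typical of alpha-alkoxy ketones and with the central Z double bond untouched at low temperature.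

Step 6
Reactants: 10 (1Z,3Z)-2,5-bis(tert-butyldimethylsilyloxy)-1-methoxy-3-nonadecylhexa-1,3,5-triene
Product: 13 2-methoxy-6-nonadecyl-1,4-benzoquinone (target), via 5-methoxy-3-nonadecylcyclohex-2-ene-1,4-dione 11 (not isolated), via 2-methoxy-6-nonadecylhydroquinone 12 (not isolated)
Conditions: constant-current electrolysis (ca. 4.2 F/mol), reticulated vitreous carbon anode, Pt cathode, divided cell, LiClO4 (0.1 M), 2,6-lutidine, MeCN/i-PrOH 4:1, 0.01 M, 0 °C
Reagents that add atoms: none
Why: Proposed new method: one-electron oxidation of the electron-rich triene at the anode should give a delocalized radical cation in which the two enol ether termini, the CH(OMe) carbon and the CH2 carbon (both donor carbons, alpha to the future C1 and C4 carbonyls), bond to each other; a second electron transfer and transfer of both silyl groups to i-PrOH should give ene-dione 11, which enolizes to hydroquinone 12, and 12, more easily oxidized than 10, is taken on to quinone 13 at the same anode, four electrons in all. The closest known reaction types are the intramolecular anodic coupling of two enol ethers, or of a silyl enol ether and a second electron-rich pi system, under these carbon anode/LiClO4/2,6-lutidine/alcohol conditions, the oxidative cyclization of bis(silyl enol ethers) to 1,4-diketones with (NH4)2Ce(NO3)6 or Cu(OTf)2, and the radical-cation (hole-catalysed) 6π-type closure of a (Z)-hexatriene; none has been used to make a quinone ring from a 2,5-bis(silyloxy)hexatriene. The ring is closed in the 6-endo-trig mode (enolendo for the siloxydiene partner), that is, between the two termini of the hexatriene. No stereocentre remains: the CH(OMe) centre of 11 forms racemic and is erased on enolization. The step needs terminus-to-terminus bonding in preference to five-ring closure at the internal C(OTBS) carbon, dimerization or solvent capture: the termini carry the largest HOMO coefficients and their union alone gives the doubly oxygen-stabilized 1,4-bis(silyloxy)cyclohexadiene radical cation, the Z central double bond holds them within bonding distance, each ketone of 9 had only one enolizable position so that 10 is a single regioisomer, and high dilution disfavours intermolecular paths. The divided cell keeps 13 from being reduced at the cathode, and the weakly nucleophilic i-PrOH and the lutidine buffer limit conjugate addition to the quinone and protodesilylation of 10.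

## Compound list

1 | 3-bromofuran | Brc1ccoc1 | starting material
2 | (3-bromofuran-2-yl)lithium | [Li]c1occc1Br | intermediate
3 | 3-bromo-2-(methoxymethyl)furan | COCc1occc1Br | intermediate
4 | 1-bromononadecane | CCCCCCCCCCCCCCCCCCCBr | starting material
5 | nonadecylmagnesium bromide | CCCCCCCCCCCCCCCCCCC[Mg]Br | intermediate
6 | 2-(methoxymethyl)-3-nonadecylfuran | COCc1occc1CCCCCCCCCCCCCCCCCCC | intermediate
7 | [5-(methoxymethyl)-4-nonadecylfuran-2-yl]lithium | [Li]c1cc(CCCCCCCCCCCCCCCCCCC)c(COC)o1 | intermediate
8 | 2-(methoxymethyl)-5-methyl-3-nonadecylfuran | COCc1oc(C)cc1CCCCCCCCCCCCCCCCCCC | intermediate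
9 | (3Z)-1-methoxy-3-nonadecylhex-3-ene-2,5-dione (the two acyl groups cis) | CC(=O)/C=C(/CCCCCCCCCCCCCCCCCCC)C(=O)COC | intermediate
10 | (1Z,3Z)-2,5-bis(tert-butyldimethylsilyloxy)-1-methoxy-3-nonadecylhexa-1,3,5-triene | C=C(O[Si](C)(C)C(C)(C)C)/C=C(/CCCCCCCCCCCCCCCCCCC)\C(O[Si](C)(C)C(C)(C)C)=C\OC | intermediate
11 | 5-methoxy-3-nonadecylcyclohex-2-ene-1,4-dione (racemic) | COC1CC(=O)C=C(CCCCCCCCCCCCCCCCCCC)C1=O | intermediate
12 | 2-methoxy-6-nonadecylbenzene-1,4-diol (2-methoxy-6-nonadecylhydroquinone) | COc1cc(O)cc(CCCCCCCCCCCCCCCCCCC)c1O | intermediate
13 | 2-methoxy-6-nonadecylcyclohexa-2,5-diene-1,4-dione (2-methoxy-6-nonadecyl-1,4-benzoquinone) | CCCCCCCCCCCCCCCCCCCC1=CC(=O)C=C(OC)C1=O | target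

## Step count and risks

Total step count: 6. Longest linear sequence: 6 steps (1 → 3 → 6 → 8 → 9 → 10 → 13).

Steps most likely to fail:

1. Step 6 (proposed new method). The radical cation may be captured by solvent or couple intermolecularly before ring closure, bonding may occur at the internal silyloxy-bearing carbon (five-ring closure), or product quinone may be consumed by Diels–Alder reaction with unreacted triene. Fallback with known chemistry, setting out from 4 and returning at 13: guaiacol is protected (MOMCl, i-Pr2NEt, CH2Cl2) to give 1-methoxy-2-(methoxymethoxy)benzene F1. F1 is lithiated ortho to the OMOM group (n-BuLi, THF, 0 °C) and alkylated with 4 to give 1-methoxy-2-(methoxymethoxy)-3-nonadecylbenzene F2. HCl in MeOH should then give 2-methoxy-6-nonadecylphenol F3. Teuber oxidation with potassium nitrosodisulfonate, (KSO3)2NO, in KH2PO4-buffered aqueous acetone should oxidize the free para position and give 13.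

2. Step 5. Competing intramolecular Mukaiyama-type aldol closure to a five-membered ring, Z-to-E isomerization of the central double bond through reversible amine addition, or gamma-deprotonation (extended enolization) may intervene. Fallback, setting out from 9 and returning at 12: slow addition of 9 to LiN(i-Pr)2 (2.2 equiv) in THF at −78 °C should give dilithium (1Z,3Z)-1-methoxy-3-nonadecylhexa-1,3,5-triene-2,5-diolate F4. F4 is oxidized in the same flask with Cu(OTf)2 (divalent copper, 2.2 equiv), an intramolecular oxidative dienolate coupling in which the reversible aldolate drains into the irreversible C–C coupling. The ring-closed dione 11 should enolize to 12 on work-up, and 12 is oxidized to 13 with Ag2O in Et2O.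

3. Step 4. Over-oxidation (Baeyer–Villiger reaction or epoxidation of the ene-dione) and acid-induced Z-to-E isomerization during isolation may occur. Fallback, setting out from 8 and returning at 9: Clauson-Kaas methoxylation (Br2, MeOH, Na2CO3, −40 °C) should give 2,5-dimethoxy-2-(methoxymethyl)-5-methyl-3-nonadecyl-2,5-dihydrofuran F5 (mixture of diastereomers), a storable bis-ketal. Mild hydrolysis (dilute aqueous oxalic acid in acetone, 0 °C) should release 9 with the cis geometry immediately before step 5.

Further compounds
F1 | step 6 | 1-methoxy-2-(methoxymethoxy)benzene | COCOc1ccccc1OC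
F2 | step 6 | 1-methoxy-2-(methoxymethoxy)-3-nonadecylbenzene | COCOc1c(OC)cccc1CCCCCCCCCCCCCCCCCCC
F3 | step 6 | 2-methoxy-6-nonadecylphenol | COc1cccc(CCCCCCCCCCCCCCCCCCC)c1O
F4 | step 5 | dilithium (1Z,3Z)-1-methoxy-3-nonadecylhexa-1,3,5-triene-2,5-diolate | [Li]OC(=C)/C=C(/CCCCCCCCCCCCCCCCCCC)\C(O[Li])=C\OC
F5 | step 4 | 2,5-dimethoxy-2-(methoxymethyl)-5-methyl-3-nonadecyl-2,5-dihydrofuran (mixture of diastereomers) | COCC1(OC)OC(C)(OC)C=C1CCCCCCCCCCCCCCCCCCC
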